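Ring A is disconnected across two of its C–C bonds, to 2,3-dimethoxybuta-1,3-diene and an ethynyl ketone on lactone C4. One thermal Diels–Alder reaction closes the six-membered carbocycle and delivers both methoxy groups at once. The feature exploited is that ring A carries its two methoxy groups on adjacent carbons (C3 and C4 of ring A), meta and para to C1, its only carbon-bearing position. Dehydrogenation, reduction of the ketone to CH2 and desilylation then finish the target. The cycloaddition precursor is the (3S,4S)-butyrolactone with a silylated C3 hydroxyl, the silyl-protected syringyl group (ring B) and a prop-2-ynoyl group on C4, built from diethyl (S)-malate.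

Key step: step 14

Remarks on the chemistry (assumptions):
- Compounds 5, 6, 16 and 19 are taken as purchased.
- Lactone numbering is O1, C2 (C=O), C3 (quaternary), C4, C5 (OCH2). ArCH2 stands for [3,5-dimethoxy-4-(triisopropylsilyloxy)phenyl]methyl, the protected ring B benzyl group.
- The carbon introduced in step 4 becomes the exocyclic carbon on C4 (later the benzylic CH2 of ring A), and the malate C4 carboxyl becomes lactone C5. With this assignment the normal anti sense of the malate dianion alkylation, together with retention at the carbinol carbon in step 7, gives the (3S,4S) arrangement of the target.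
- The phenol is carried as a triisopropylsilyl ether so that the alkyl benzyl ether can be hydrogenolysed in step 10 without freeing the phenol.
- The ynone 18 and the cycloadduct 20 are (3S,4S) like the target, although the ranking of the substituents on C4 differs.

Step 1
Reactants: 1 syringaldehyde (4-hydroxy-3,5-dimethoxybenzaldehyde)
Product: 2 3,5-dimethoxy-4-(triisopropylsilyloxy)benzaldehyde
Conditions: TIPSCl, imidazole, DMF, 40 °C
Reagents that add atoms: chlorotriisopropylsilane, CC(C)[Si](Cl)(C(C)C)C(C)C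
Why: Imidazole-mediated O-silylation of the phenol gives a silyl ether that should withstand the amide bases, borane, hydrogenolysis and oxidations ahead.

Step 2
Reactants: 2 3,5-dimethoxy-4-(triisopropylsilyloxy)benzaldehyde
Product: 3 [3,5-dimethoxy-4-(triisopropylsilyloxy)phenyl]methanol
Conditions: NaBH4, MeOH, 0 °C
Reagents that add atoms: none
Why: Borohydride reduction of the aldehyde is chemoselective and leaves the aryl silyl ether untouched.

Step 3
Reactants: 3 [3,5-dimethoxy-4-(triisopropylsilyloxy)phenyl]methanol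
Product: 4 [4-(bromomethyl)-2,6-dimethoxyphenoxy]triisopropylsilane (ArCH2Br)
Conditions: CBr4, PPh3, CH2Cl2, 0 °C; used without storage
Reagents that add atoms: carbon tetrabromide, BrC(Br)(Br)Br
Why: The Appel reaction converts the benzylic alcohol to the bromide under neutral conditions that spare the silyl ether.

Step 4
Reactants: 5 diethyl (S)-malate; 6 benzyl chloromethyl ether
Product: 7 diethyl (2S,3R)-3-[(benzyloxy)methyl]-2-hydroxybutanedioate
Conditions: LDA (2.2 equiv), THF, −78 → −20 °C; then 6, −78 → −10 °C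
Reagents that add atoms: none
Why: In this Fráter–Seebach alkylation the chelated lithium alkoxide–enolate of the β-hydroxy ester is alkylated at C3 anti to the C2 oxygen, so the existing (2S) carbinol sets the new (3R) centre, the future lactone C4.

Step 5
Reactants: 7 diethyl (2S,3R)-3-[(benzyloxy)methyl]-2-hydroxybutanedioate
Product: 8 (2S,3R)-3-[(benzyloxy)methyl]-2-hydroxybutanedioic acid
Conditions: KOH, H2O/THF, rt; then aq HCl
Reagents that add atoms: potassium hydroxide, [K+].[OH-]
Why: Saponification of both ethyl esters is fast, and the resulting dicarboxylate is not prone to enolization, so C3 should keep its configuration.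

Step 6
Reactants: 8 (2S,3R)-3-[(benzyloxy)methyl]-2-hydroxybutanedioic acid
Product: 9 (2R)-3-(benzyloxy)-2-[(2S,4S)-2-tert-butyl-5-oxo-1,3-dioxolan-4-yl]propanoic acid (cis-dioxolanone)
Conditions: tBuCHO, TsOH (cat.), H2SO4 (cat.), pentane, reflux, Dean–Stark; crystallization
Reagents that add atoms: pivalaldehyde (2,2-dimethylpropanal), CC(C)(C)C=O
Why: Acid-catalysed acetalization of the α-hydroxy acid (Seebach dioxolanone formation, self-regeneration of stereocentres) should favour the five-membered cis-acetal under equilibrating conditions, the new acetal centre being set by the C2 carbinol centre.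

Step 7
Reactants: 9 (2R)-3-(benzyloxy)-2-[(2S,4S)-2-tert-butyl-5-oxo-1,3-dioxolan-4-yl]propanoic acid; 4 ArCH2Br
Product: 10 (2R)-3-(benzyloxy)-2-[(2S,4S)-4-(ArCH2)-2-tert-butyl-5-oxo-1,3-dioxolan-4-yl]propanoic acid
Conditions: LiHMDS (2.2 equiv), THF, −78 °C; then 4, −78 → −20 °C
Reagents that add atoms: none
Why: Enolate alkylation of the carboxylate–dioxolanone dianion should occur on the face opposite the tert-butyl group, so the benzyl group takes the place of H with net retention and fixes the quaternary centre (future lactone C3) as S.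

Step 8
Reactants: 10 (2R)-3-(benzyloxy)-2-[(2S,4S)-4-(ArCH2)-2-tert-butyl-5-oxo-1,3-dioxolan-4-yl]propanoic acid
Product: 12 (3S,4S)-3-(ArCH2)-4-[(benzyloxy)methyl]-3-hydroxyoxolan-2-one, via primary alcohol 11 (not isolated)
Conditions: BH3·SMe2, THF, 0 °C → rt; MeOH; then TFA (cat.), CH2Cl2, rt
Reagents that add atoms: none
Why: Borane reduces the free carboxylic acid far faster than the dioxolanone carbonyl, and acid then drives translactonization of the new primary alcohol onto that carbonyl with loss of pivalaldehyde, no stereocentre being touched.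

Step 9
Reactants: 12 (3S,4S)-3-(ArCH2)-4-[(benzyloxy)methyl]-3-hydroxyoxolan-2-one
Product: 13 (3S,4S)-3-(ArCH2)-4-[(benzyloxy)methyl]-3-(triethylsilyloxy)oxolan-2-one
Conditions: TESOTf, 2,6-lutidine, CH2Cl2, 0 °C → rt
Reagents that add atoms: triethylsilyl trifluoromethanesulfonate, CC[Si](CC)(CC)OS(=O)(=O)C(F)(F)F
Why: Silylation with a silyl triflate is strong enough for the hindered tertiary alcohol, and the silyl ether later blocks oxa-Michael addition to the ynone and retro-aldol cleavage.

Step 10
Reactants: 13 (3S,4S)-3-(ArCH2)-4-[(benzyloxy)methyl]-3-(triethylsilyloxy)oxolan-2-one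
Product: 14 (3S,4S)-3-(ArCH2)-4-(hydroxymethyl)-3-(triethylsilyloxy)oxolan-2-one
Conditions: H2 (1 atm), 10% Pd/C, EtOAc, rt
Reagents that add atoms: none
Why: Hydrogenolysis of the alkyl benzyl ether in a neutral aprotic solvent should leave both silyl ethers and the lactone intact and avoid migration of the lactone between the two CH2O arms on C4.

Step 11
Reactants: 14 (3S,4S)-3-(ArCH2)-4-(hydroxymethyl)-3-(triethylsilyloxy)oxolan-2-one
Product: 15 (3S,4S)-4-(ArCH2)-5-oxo-4-(triethylsilyloxy)oxolane-3-carbaldehyde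
Conditions: Dess–Martin periodinane (DMP), CH2Cl2, 0 °C → rt; used at once
Reagents that add atoms: none
Why: Dess–Martin oxidation takes the primary alcohol to the aldehyde under near-neutral conditions that should not epimerize the adjacent C–H centre.

Step 12
Reactants: 15 (3S,4S)-4-(ArCH2)-5-oxo-4-(triethylsilyloxy)oxolane-3-carbaldehyde; 16 ethynylmagnesium bromide
Product: 17 (3S,4R)-3-(ArCH2)-4-(1-hydroxyprop-2-yn-1-yl)-3-(triethylsilyloxy)oxolan-2-one (both carbinol epimers)
Conditions: 16 (1.5 equiv), THF, −78 → −40 °C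
Reagents that add atoms: none
Why: Grignard 1,2-addition of the weakly basic alkynyl reagent to the aldehyde at low temperature should outpace enolization and attack on the hindered lactone, and the uncontrolled carbinol centre is removed in the next step.

Step 13
Reactants: 17 (3S,4R)-3-(ArCH2)-4-(1-hydroxyprop-2-yn-1-yl)-3-(triethylsilyloxy)oxolan-2-one
Product: 18 (3S,4S)-3-(ArCH2)-4-(prop-2-ynoyl)-3-(triethylsilyloxy)oxolan-2-one
Conditions: DMP, CH2Cl2, 0 °C → rt
Reagents that add atoms: none
Why: Dess–Martin oxidation of the propargylic alcohol gives the terminal ynone, which erases the carbinol centre and activates the alkyne as a dienophile.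

Step 14
Reactants: 18 (3S,4S)-3-(ArCH2)-4-(prop-2-ynoyl)-3-(triethylsilyloxy)oxolan-2-one; 19 2,3-dimethoxybuta-1,3-diene
Product: 20 (3S,4S)-3-(ArCH2)-4-(4,5-dimethoxycyclohexa-1,4-diene-1-carbonyl)-3-(triethylsilyloxy)oxolan-2-one
Conditions: 19 (4 equiv), BHT (cat.), toluene, 90 °C, sealed tube
Reagents that add atoms: none
Why: A concerted, suprafacial normal-electron-demand [4+2] cycloaddition joins the two terminal CH2 carbons of the electron-rich diene to the two alkyne carbons of the electron-poor ynone; the closest known reaction type is the thermal Diels–Alder reaction of alkynyl ketones with 2,3-dialkoxybutadienes. The six-membered carbocycle is closed by intermolecular [4+2] annulation (two C–C bonds in one event, no tethered cyclization) and emerges as a cyclohexa-1,4-diene, one dehydrogenation away from ring A. No stereocentre is formed, and lactone C3 and C4 are spectators. Because the diene is symmetric there is no regiochemical question, and the methoxy groups necessarily end up on adjacent carbons meta and para to the acyl carbon. The selectivity needed is chemoselectivity for the alkyne: the triethylsilyl ether on the C3 oxygen excludes 6-endo oxa-Michael addition to the ynone, and the neutral, base-free medium avoids enolization at C4 and with it epimerization or β-elimination of the lactone oxygen.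

Step 15
Reactants: 20 (3S,4S)-3-(ArCH2)-4-(4,5-dimethoxycyclohexa-1,4-diene-1-carbonyl)-3-(triethylsilyloxy)oxolan-2-one
Product: 21 (3S,4S)-3-(ArCH2)-4-(3,4-dimethoxybenzoyl)-3-(triethylsilyloxy)oxolan-2-one
Conditions: DDQ (1.1 equiv), toluene, rt (crude 20)
Reagents that add atoms: none
Why: Oxidative aromatization of the cyclohexa-1,4-diene by hydride abstraction with DDQ is driven by arene formation and should be much faster than oxidation at any other benzylic position.

Step 16
Reactants: 21 (3S,4S)-3-(ArCH2)-4-(3,4-dimethoxybenzoyl)-3-(triethylsilyloxy)oxolan-2-one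
Product: 23 (3S,4S)-3-(ArCH2)-4-[(3,4-dimethoxyphenyl)methyl]-3-(triethylsilyloxy)oxolan-2-one, via benzylic alcohol 22 (not isolated)
Conditions: H2 (4 bar), 10% Pd/C, AcOH/EtOAc, 45 °C
Reagents that add atoms: none
Why: Catalytic hydrogenation of the electron-rich aryl ketone to the benzylic alcohol and hydrogenolysis of its benzylic C–O bond (aryl ketone to methylene reduction over Pd) take place on the metal in weakly acidic medium, which limits free benzylic cation chemistry, and C4 is no longer epimerizable afterwards.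

Step 17
Reactants: 23 (3S,4S)-3-(ArCH2)-4-[(3,4-dimethoxyphenyl)methyl]-3-(triethylsilyloxy)oxolan-2-one
Product: 24 (3S,4S)-4-[(3,4-dimethoxyphenyl)methyl]-3-hydroxy-3-[(4-hydroxy-3,5-dimethoxyphenyl)methyl]oxolan-2-one (target)
Conditions: TBAF, AcOH, THF, 0 °C → rt
Reagents that add atoms: none
Why: Fluoride-mediated desilylation cleaves both the tertiary triethylsilyl ether and the aryl triisopropylsilyl ether, and the acetic acid buffer keeps the lactone and the phenol away from strong base.

Compound list
1 | syringaldehyde (4-hydroxy-3,5-dimethoxybenzaldehyde) | COc1cc(C=O)cc(OC)c1O | starting material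
2 | 3,5-dimethoxy-4-(triisopropylsilyloxy)benzaldehyde | COc1cc(C=O)cc(OC)c1O[Si](C(C)C)(C(C)C)C(C)C | intermediate
3 | [3,5-dimethoxy-4-(triisopropylsilyloxy)phenyl]methanol | COc1cc(CO)cc(OC)c1O[Si](C(C)C)(C(C)C)C(C)C | intermediate
4 | [4-(bromomethyl)-2,6-dimethoxyphenoxy]triisopropylsilane | COc1cc(CBr)cc(OC)c1O[Si](C(C)C)(C(C)C)C(C)C | intermediate
5 | diethyl (S)-malate (diethyl (2S)-2-hydroxybutanedioate) | CCOC(=O)C[C@H](O)C(=O)OCC | starting material
6 | benzyl chloromethyl ether | ClCOCc1ccccc1 | starting material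
7 | diethyl (2S,3R)-3-[(benzyloxy)methyl]-2-hydroxybutanedioate | CCOC(=O)[C@H](COCc1ccccc1)[C@H](O)C(=O)OCC | intermediate
8 | (2S,3R)-3-[(benzyloxy)methyl]-2-hydroxybutanedioic acid | OC(=O)[C@H](COCc1ccccc1)[C@H](O)C(=O)O | intermediate
9 | (2R)-3-(benzyloxy)-2-[(2S,4S)-2-tert-butyl-5-oxo-1,3-dioxolan-4-yl]propanoic acid | OC(=O)[C@H](COCc1ccccc1)[C@@H]1O[C@H](C(C)(C)C)OC1=O | intermediate
10 | (2R)-3-(benzyloxy)-2-[(2S,4S)-2-tert-butyl-4-{[3,5-dimethoxy-4-(triisopropylsilyloxy)phenyl]methyl}-5-oxo-1,3-dioxolan-4-yl]propanoic acid | OC(=O)[C@H](COCc1ccccc1)[C@]1(Cc2cc(OC)c(O[Si](C(C)C)(C(C)C)C(C)C)c(OC)c2)O[C@H](C(C)(C)C)OC1=O | intermediate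
11 | (2S,5S)-5-[(2R)-1-(benzyloxy)-3-hydroxypropan-2-yl]-2-tert-butyl-5-{[3,5-dimethoxy-4-(triisopropylsilyloxy)phenyl]methyl}-1,3-dioxolan-4-one | OC[C@H](COCc1ccccc1)[C@]1(Cc2cc(OC)c(O[Si](C(C)C)(C(C)C)C(C)C)c(OC)c2)O[C@H](C(C)(C)C)OC1=O | intermediate
12 | (3S,4S)-4-[(benzyloxy)methyl]-3-{[3,5-dimethoxy-4-(triisopropylsilyloxy)phenyl]methyl}-3-hydroxyoxolan-2-one | c1ccccc1COC[C@H]2COC(=O)[C@]2(O)Cc3cc(OC)c(O[Si](C(C)C)(C(C)C)C(C)C)c(OC)c3 | intermediate
13 | (3S,4S)-4-[(benzyloxy)methyl]-3-{[3,5-dimethoxy-4-(triisopropylsilyloxy)phenyl]methyl}-3-(triethylsilyloxy)oxolan-2-one | c1ccccc1COC[C@H]2COC(=O)[C@]2(O[Si](CC)(CC)CC)Cc3cc(OC)c(O[Si](C(C)C)(C(C)C)C(C)C)c(OC)c3 | intermediate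
14 | (3S,4S)-3-{[3,5-dimethoxy-4-(triisopropylsilyloxy)phenyl]methyl}-4-(hydroxymethyl)-3-(triethylsilyloxy)oxolan-2-one | OC[C@H]1COC(=O)[C@]1(O[Si](CC)(CC)CC)Cc1cc(OC)c(O[Si](C(C)C)(C(C)C)C(C)C)c(OC)c1 | intermediate
15 | (3S,4S)-4-{[3,5-dimethoxy-4-(triisopropylsilyloxy)phenyl]methyl}-5-oxo-4-(triethylsilyloxy)oxolane-3-carbaldehyde | O=C[C@H]1COC(=O)[C@]1(O[Si](CC)(CC)CC)Cc1cc(OC)c(O[Si](C(C)C)(C(C)C)C(C)C)c(OC)c1 | intermediate
16 | ethynylmagnesium bromide | C#C[Mg]Br | starting material
17 | (3S,4R)-3-{[3,5-dimethoxy-4-(triisopropylsilyloxy)phenyl]methyl}-4-(1-hydroxyprop-2-yn-1-yl)-3-(triethylsilyloxy)oxolan-2-one, both carbinol epimers | C#CC(O)[C@H]1COC(=O)[C@]1(O[Si](CC)(CC)CC)Cc1cc(OC)c(O[Si](C(C)C)(C(C)C)C(C)C)c(OC)c1 | intermediate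
18 | (3S,4S)-3-{[3,5-dimethoxy-4-(triisopropylsilyloxy)phenyl]methyl}-4-(prop-2-ynoyl)-3-(triethylsilyloxy)oxolan-2-one | C#CC(=O)[C@H]1COC(=O)[C@]1(O[Si](CC)(CC)CC)Cc1cc(OC)c(O[Si](C(C)C)(C(C)C)C(C)C)c(OC)c1 | intermediate
19 | 2,3-dimethoxybuta-1,3-diene | C=C(OC)C(OC)=C | starting material
20 | (3S,4S)-4-(4,5-dimethoxycyclohexa-1,4-diene-1-carbonyl)-3-{[3,5-dimethoxy-4-(triisopropylsilyloxy)phenyl]methyl}-3-(triethylsilyloxy)oxolan-2-one | COC1=C(OC)CC(C(=O)[C@H]2COC(=O)[C@]2(O[Si](CC)(CC)CC)Cc2cc(OC)c(O[Si](C(C)C)(C(C)C)C(C)C)c(OC)c2)=CC1 | intermediate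
21 | (3S,4S)-4-(3,4-dimethoxybenzoyl)-3-{[3,5-dimethoxy-4-(triisopropylsilyloxy)phenyl]methyl}-3-(triethylsilyloxy)oxolan-2-one | COc1ccc(C(=O)[C@H]2COC(=O)[C@]2(O[Si](CC)(CC)CC)Cc2cc(OC)c(O[Si](C(C)C)(C(C)C)C(C)C)c(OC)c2)cc1OC | intermediate
22 | (3S,4R)-4-[(3,4-dimethoxyphenyl)(hydroxy)methyl]-3-{[3,5-dimethoxy-4-(triisopropylsilyloxy)phenyl]methyl}-3-(triethylsilyloxy)oxolan-2-one, both carbinol epimers | COc1ccc(C(O)[C@H]2COC(=O)[C@]2(O[Si](CC)(CC)CC)Cc2cc(OC)c(O[Si](C(C)C)(C(C)C)C(C)C)c(OC)c2)cc1OC | intermediate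
23 | (3S,4S)-4-[(3,4-dimethoxyphenyl)methyl]-3-{[3,5-dimethoxy-4-(triisopropylsilyloxy)phenyl]methyl}-3-(triethylsilyloxy)oxolan-2-one | COc1ccc(C[C@H]2COC(=O)[C@]2(O[Si](CC)(CC)CC)Cc2cc(OC)c(O[Si](C(C)C)(C(C)C)C(C)C)c(OC)c2)cc1OC | intermediate
24 | (3S,4S)-4-[(3,4-dimethoxyphenyl)methyl]-3-hydroxy-3-[(4-hydroxy-3,5-dimethoxyphenyl)methyl]oxolan-2-one | COc1ccc(C[C@H]2COC(=O)[C@]2(O)Cc2cc(OC)c(O)c(OC)c2)cc1OC | target

Total step count: 17. Longest linear sequence: 14 steps (steps 4 to 17 from diethyl (S)-malate; the branch from syringaldehyde through steps 1 to 3 and 7 to 17 is equally long).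

Steps most likely to fail

Step 14. The cycloaddition may be slow, since only the s-cis conformer of the diene reacts, while diene and ynone oligomerize on prolonged heating. Enolization at C4 could then lead to epimerization or to opening of the lactone by β-elimination. The fallback gives up building ring A and brings it in intact. It sets out from aldehyde 15: addition of the organocerium reagent made from 3,4-dimethoxyphenylmagnesium bromide and CeCl3 (THF, −78 °C) should give the benzylic alcohol 22, this time isolated. The route is rejoined at 22, which the hydrogenolysis conditions of step 16 take on to 23. No new compound is made (F0).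

Step 16. The reduction may stall at the benzylic alcohol. If stronger acid is added to force it, ionization of that alcohol may be followed by Friedel–Crafts attack of the electron-rich ring B on the benzylic carbon, closing a tetralin, or by premature loss of the triethylsilyl group. The fallback separates reduction and C–O cleavage and needs no acid. It sets out from ketone 21: reduction with NaBH4 and CeCl3 (MeOH/THF, −40 °C) should give alcohol 22 as an isolated compound. Acetylation (Ac2O, pyridine, DMAP) would give the benzylic acetate F1, and hydrogenolysis of this benzylic ester (H2, 10% Pd/C, EtOAc, rt) should deliver 23, where the route is rejoined.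

Step 12. The basic acetylide may deprotonate the aldehyde α-carbon, leading to epimerization at C4 or β-elimination of the lactone oxygen, or may attack the lactone carbonyl. The fallback forms the ynone by acyl cross-coupling and avoids a carbanion next to the aldehyde. It sets out from aldehyde 15: chlorite oxidation (NaClO2, NaH2PO4, 2-methylbut-2-ene, tBuOH/H2O) should give the carboxylic acid F2. Neutral chlorination with 1-chloro-N,N,2-trimethylprop-1-en-1-amine (CH2Cl2, 0 °C) would give the acid chloride F3. Stille acylation with tributyl(ethynyl)stannane (Pd(PPh3)4, zerovalent palladium, toluene, rt → 50 °C) should give ynone 18 directly, where the route is rejoined without steps 12 and 13.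

Further compounds
F0 | step 14 | none | none
F1 | step 16 | (3S,4R)-4-[acetoxy(3,4-dimethoxyphenyl)methyl]-3-{[3,5-dimethoxy-4-(triisopropylsilyloxy)phenyl]methyl}-3-(triethylsilyloxy)oxolan-2-one, both epimers at the acetoxy carbon | COc1ccc(C(OC(C)=O)[C@H]2COC(=O)[C@]2(O[Si](CC)(CC)CC)Cc2cc(OC)c(O[Si](C(C)C)(C(C)C)C(C)C)c(OC)c2)cc1OC
F2 | step 12 | (3S,4S)-4-{[3,5-dimethoxy-4-(triisopropylsilyloxy)phenyl]methyl}-5-oxo-4-(triethylsilyloxy)oxolane-3-carboxylic acid | OC(=O)[C@H]1COC(=O)[C@]1(O[Si](CC)(CC)CC)Cc1cc(OC)c(O[Si](C(C)C)(C(C)C)C(C)C)c(OC)c1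
F3 | step 12 | (3S,4S)-4-{[3,5-dimethoxy-4-(triisopropylsilyloxy)phenyl]methyl}-5-oxo-4-(triethylsilyloxy)oxolane-3-carbonyl chloride | ClC(=O)[C@H]1COC(=O)[C@]1(O[Si](CC)(CC)CC)Cc1cc(OC)c(O[Si](C(C)C)(C(C)C)C(C)C)c(OC)c1
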